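Ring A (C1–C5) carries the feature the plan rests on. The tertiary C4–OH and carbon C6 on C5 are cis, so C4–C5–C6 is a β-hydroxy carbonyl array, and C6 is trans to C10 on quaternary C1 (trans ring fusion C1–C5).
Ring B (C1, C5–C10) is formed last. It is cut at C8=C9 (ring-closing metathesis) and at C6–C7 (methallyl addition to a C6 aldehyde), and the anisate goes onto C6–OH before the C9 vinyl group is unveiled.
Ring A is formed first. It is cut at C3–C4, a SmI2 Barbier closure of a C3 iodide onto the C4 isobutyryl ketone of a β-keto ester whose C6 ester binds samarium.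
C9 passes through that closure as CH2OTBS. A C9=CH2 group would lie 5-exo to both a C3 radical and a C4 ketyl, and the three operations that make the vinyl group are only postponed.
C1 and C10 come from Sharpless epoxidation of a Z-allylic alcohol and allyl-Grignard opening at tertiary C1 with inversion. The allyl group becomes the C5–C6 ester arm, and aldol addition plus oxidation brings in C4.
Key step: step 13

Numbering: C1 is the methyl-bearing quaternary fusion carbon, C2 and C3 are the CH2 groups of ring A, and C4 is the carbinol carrying isopropyl. C5 is the fusion CH, C6 the acyloxy carbon, C7 a CH2, C8 the alkene carbon with methyl, C9 the alkene CH, and C10 the free secondary carbinol. TBS = tert-butyldimethylsilyl.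
Assumption: the SMILES is read as 1S,4R,5S,6S,10R in this numbering. C10 must then be R in the epoxy alcohol, which calls for D-(−)-tartrate, because L-(+)-tartrate gives the 2S epoxy alcohols.

Step 1
Reactants: 1 benzyl but-3-yn-1-yl ether; 2 methyl chloroformate
Product: 4 methyl 5-(benzyloxy)pent-2-ynoate, via lithium acetylide 3 (not isolated)
Conditions: n-BuLi, THF, −78 °C; then ClCO2Me, −78 to 0 °C
Reagents that add atoms: none
Why: Deprotonation of the terminal alkyne and C-acylation of the acetylide by the chloroformate (acetylide carboxylation) brings in C9 as an ester carbon.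

Step 2
Reactants: 4 methyl 5-(benzyloxy)pent-2-ynoate
Product: 5 methyl (Z)-5-(benzyloxy)-3-methylpent-2-enoate
Conditions: Me2CuLi (MeLi, CuI), THF, −78 °C; MeOH, then aq NH4Cl at −78 °C
Reagents that add atoms: lithium dimethylcuprate, [Li+].C[Cu-]C
Why: Syn carbocupration of the ynoate puts methyl and copper on the same side, and a cold protic quench keeps that geometry, so the C2–C3 chain ends cis to the ester (Z).

Step 3
Reactants: 5 methyl (Z)-5-(benzyloxy)-3-methylpent-2-enoate
Product: 6 (Z)-5-(benzyloxy)-3-methylpent-2-en-1-ol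
Conditions: i-Bu2AlH (2.5 equiv), CH2Cl2, −78 to 0 °C; aq Rochelle salt
Reagents that add atoms: none
Why: 1,2-Reduction of the conjugated ester by the aluminium hydride gives the allylic alcohol without touching the Z alkene or the benzyl ether.

Step 4
Reactants: 6 (Z)-5-(benzyloxy)-3-methylpent-2-en-1-ol
Product: 7 [(2R,3S)-3-[2-(benzyloxy)ethyl]-3-methyloxiran-2-yl]methanol
Conditions: Ti(OiPr)4 (cat.), D-(−)-diethyl tartrate (cat.), t-BuOOH, 4 Å MS, CH2Cl2, −20 °C
Reagents that add atoms: tert-butyl hydroperoxide, CC(C)(C)OO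
Why: In the Katsuki–Sharpless asymmetric epoxidation the titanium/D-(−)-tartrate catalyst delivers oxygen to the face that gives the 2R epoxy alcohol, and suprafacial addition to the Z alkene fixes C10 and C1 together.

Step 5
Reactants: 7 [(2R,3S)-3-[2-(benzyloxy)ethyl]-3-methyloxiran-2-yl]methanol; 8 allylmagnesium chloride
Product: 9 (2S,3R)-3-[2-(benzyloxy)ethyl]-3-methylhex-5-ene-1,2-diol
Conditions: allylMgCl (5 equiv), THF, 0 °C to rt; aq NH4Cl
Reagents that add atoms: none
Why: This is an allylmagnesium halide opening of a trisubstituted 2,3-epoxy alcohol at the more substituted carbon, in which magnesium held by the alkoxide and epoxide oxygens loosens the tertiary C1–O bond and allyl enters from the rear, so quaternary C1 forms with inversion while C10–O is untouched.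

Step 6
Reactants: 9 (2S,3R)-3-[2-(benzyloxy)ethyl]-3-methylhex-5-ene-1,2-diol
Product: 10 the C9,C10-bis-TBS ether of 9
Conditions: TBSOTf (2.5 equiv), 2,6-lutidine, CH2Cl2, 0 °C
Reagents that add atoms: tert-butyldimethylsilyl triflate, CC(C)(C)[Si](C)(C)OS(=O)(=O)C(F)(F)F
Why: The silyl triflate is reactive enough for the neopentyl-type C10–OH, so both hydroxyls are capped in one silyl ether protection.

Step 7
Reactants: 10 the C9,C10-bis-TBS ether of 9
Product: 11 (3R,4S)-4,5-bis(TBSO)-3-methyl-3-(prop-2-en-1-yl)pentan-1-ol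
Conditions: Na, NH3(l), THF, −78 °C; solid NH4Cl
Reagents that add atoms: none
Why: Dissolving-metal cleavage removes the benzyl ether, while the isolated terminal alkene and the silyl ethers are inert under brief treatment at −78 °C.

Step 8
Reactants: 11 (3R,4S)-4,5-bis(TBSO)-3-methyl-3-(prop-2-en-1-yl)pentan-1-ol
Product: 12 (4R,5S)-5,6-bis(TBSO)-4-(2-chloroethyl)-4-methylhex-1-ene
Conditions: PPh3, N-chlorosuccinimide, THF, 0 °C to rt
Reagents that add atoms: N-chlorosuccinimide, O=C1CCC(=O)N1Cl
Why: Appel-type chlorination under neutral conditions converts C3–OH before any C6 ester exists, which rules out δ-lactone formation between them, and the chloride is inert in steps 9 to 11.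

Step 9
Reactants: 12 (4R,5S)-5,6-bis(TBSO)-4-(2-chloroethyl)-4-methylhex-1-ene
Product: 13 methyl (3R,4S)-4,5-bis(TBSO)-3-(2-chloroethyl)-3-methylpentanoate
Conditions: O3, NaOH, MeOH/CH2Cl2, −78 °C
Reagents that add atoms: ozone, [O-][O+]=O; methanol, CO
Why: Ozonolysis in methanolic NaOH (Marshall protocol) takes a terminal alkene directly to the methyl ester with loss of the CH2 terminus, trimming allyl to the C5–C6 arm under conditions that spare silyl ethers and chloride.

Step 10
Reactants: 13 methyl (3R,4S)-4,5-bis(TBSO)-3-(2-chloroethyl)-3-methylpentanoate; 14 isobutyraldehyde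
Product: 16 methyl (3S,4S)-4,5-bis(TBSO)-3-(2-chloroethyl)-2-(1-hydroxy-2-methylpropyl)-3-methylpentanoate (mixture at C4 and C5), via lithium enolate 15 (not isolated)
Conditions: LiN(iPr)2, THF, −78 °C; then i-PrCHO, −78 °C; AcOH quench
Reagents that add atoms: none
Why: Kinetic ester enolate formation and aldol addition make the C4–C5 bond, and the two new centres do not matter because C4 is oxidised next and C5 stays epimerisable.

Step 11
Reactants: 16 aldol adduct
Product: 17 methyl (3S,4S)-4,5-bis(TBSO)-3-(2-chloroethyl)-3-methyl-2-(2-methylpropanoyl)pentanoate (C5 epimers)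
Conditions: Dess–Martin periodinane, NaHCO3, CH2Cl2, rt
Reagents that add atoms: none
Why: Dess–Martin oxidation of the β-hydroxy ester gives the β-keto ester under near-neutral conditions that leave silyl ethers and chloride alone.

Step 12
Reactants: 17 chloro β-keto ester
Product: 18 methyl (3S,4S)-4,5-bis(TBSO)-3-(2-iodoethyl)-3-methyl-2-(2-methylpropanoyl)pentanoate (C5 epimers)
Conditions: NaI (10 equiv), acetone, reflux, dark
Reagents that add atoms: sodium iodide, [Na+].[I-]
Why: Finkelstein exchange, driven by precipitation of NaCl, installs the C3 iodide last and without base, so the enol oxygen is not alkylated at C3.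

Step 13
Reactants: 18 iodo β-keto ester
Product: 20 methyl (1R,2R,5S)-5-[(1S)-1,2-bis(TBSO)ethyl]-2-hydroxy-5-methyl-2-(propan-2-yl)cyclopentane-1-carboxylate, via C3 alkylsamarium diiodide 19 (not isolated)
Conditions: SmI2 (2.5 equiv, 0.1 M), THF, −78 °C to rt; aq NaHCO3
Reagents that add atoms: none
Why: Divalent samarium transfers one electron to the C3–I bond and a second to the primary radical, giving alkylsamarium 19, which adds to the C4 ketone; the closest known reaction type is the SmI2-promoted intramolecular Barbier cyclization of 2-(3-iodopropyl) β-keto esters to cis-2-hydroxycyclopentanecarboxylates. Ring A closes in the 5-exo-trig mode through the new C3–C4 bond. C4 is controlled by trivalent samarium held between the C4 and C6 carbonyl oxygens, because this chelate ring ends cis-fused to the new cyclopentane, so C4–OH and C6 are cis and isopropyl goes to the other face. C5 is controlled by C1: the C5–H of the samarium-bound β-dicarbonyl is labile, the samarium alkoxide already formed can shuttle the proton during the slow warm-up, and the epimer that places C6 beside the C1 methyl and anti to the bulky C10 side chain should close faster. The step needs attack on the ketone in preference to radical pathways and to the ester, and 18 secures this because C9 is sp3 (no alkene within reach of C3 or C4), no leaving group sits β to C3 or α to C4, attack at C6 would need a four-membered ring, and HMPA is left out so that the chelate stays intact.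

Step 14
Reactants: 20 cyclopentanol ester
Product: 21 C6 primary alcohol / C4 tertiary alcohol (1S,4R,5S,10S diol, bis-TBS)
Conditions: LiAlH4, Et2O, 0 °C to rt; Fieser work-up
Reagents that add atoms: none
Why: Hydride reduction of the hindered ester to the primary alcohol outruns any retro-aldol cleavage because C4–OH is bound at once as an aluminium alkoxide.

Step 15
Reactants: 21 diol
Product: 22 β-hydroxy aldehyde (C6 = CHO; 1S,4R,5R,10S)
Conditions: Dess–Martin periodinane, NaHCO3, CH2Cl2, 0 °C to rt
Reagents that add atoms: none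
Why: Only the primary C6–OH can be oxidised, and the buffered Dess–Martin oxidation involves no base that could trigger retro-aldol cleavage or C5 epimerisation.

Step 16
Reactants: 22 β-hydroxy aldehyde; 23 tributyl(2-methylallyl)stannane
Product: 24 C6 homoallylic alcohol (1S,4R,5S,6S,10S)
Conditions: MgBr2·OEt2 (3 equiv), CH2Cl2, −78 °C; then 23, −78 to −20 °C
Reagents that add atoms: none
Why: In this chelation-controlled (Keck-type) allylstannane addition magnesium bridges C4–OH and the C6 carbonyl oxygen, isopropyl sits equatorial and C3 axial on the six-membered chelate, and the methallyl group therefore enters on the H5 face anti to C1, which gives 6S.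

Step 17
Reactants: 24 C6 homoallylic alcohol; 25 4-methoxybenzoyl chloride
Product: 26 C6 4-methoxybenzoate
Conditions: 25, Et3N, DMAP, CH2Cl2, rt to 40 °C
Reagents that add atoms: none
Why: DMAP-catalysed acylation takes the secondary C6–OH and leaves the tertiary C4–OH, and the ester of the target also protects C6 during steps 18 to 21.

Step 18
Reactants: 26 C6 4-methoxybenzoate
Product: 27 C9 primary alcohol (C10–OTBS kept)
Conditions: HF·pyridine, pyridine, THF, 0 °C
Reagents that add atoms: none
Why: Selective desilylation works because the primary C9 silyl ether is cleaved far faster than the secondary C10 silyl ether next to quaternary C1.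

Step 19
Reactants: 27 C9 primary alcohol
Product: 28 C9 aldehyde (α-silyloxy aldehyde)
Conditions: Dess–Martin periodinane, NaHCO3, CH2Cl2, rt
Reagents that add atoms: none
Why: Dess–Martin oxidation converts the only oxidisable hydroxyl under non-basic conditions, so C10 is not epimerised.

Step 20
Reactants: 28 C9 aldehyde
Product: 29 diene with C9 vinyl and C8 methallyl termini (1S,4R,5S,6S,10R)
Conditions: Ph3PCH3Br, KOtBu, THF, 0 °C; then 28, −78 to 0 °C
Reagents that add atoms: methyltriphenylphosphonium bromide, C[P+](c1ccccc1)(c1ccccc1)c1ccccc1.[Br-]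
Why: Wittig methylenation of the α-silyloxy aldehyde at low temperature is faster than enolisation at C10 or attack on the aryl ester.

Step 21
Reactants: 29 diene
Product: 30 C10-TBS ether of the target
Conditions: second-generation Grubbs catalyst (10 mol %), toluene (2 mM), 80 °C
Reagents that add atoms: none
Why: Ring-closing metathesis of the monosubstituted C9 alkene with the 1,1-disubstituted C8 alkene closes ring B as the trisubstituted cycloheptene, which can only be Z, with loss of ethylene and no change at any stereocentre.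

Step 22
Reactants: 30 C10-TBS ether of the target
Product: 31 target (1S,4R,5S,6S,10R)
Conditions: Bu4NF, AcOH (1:1), THF, rt to 45 °C
Reagents that add atoms: none
Why: Buffered fluoride desilylation frees the allylic C10–OH without acid, which could ionise the allylic alcohol, and without free alkoxide, which could move the anisate.

Compound list
1 | benzyl but-3-yn-1-yl ether | C#CCCOCc1ccccc1 | starting material
2 | methyl chloroformate | COC(=O)Cl | starting material
3 | lithium 4-(benzyloxy)but-1-yn-1-ide (not isolated) | [Li]C#CCCOCc1ccccc1 | intermediate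
4 | methyl 5-(benzyloxy)pent-2-ynoate | COC(=O)C#CCCOCc1ccccc1 | intermediate
5 | methyl (Z)-5-(benzyloxy)-3-methylpent-2-enoate | COC(=O)/C=C(/C)CCOCc1ccccc1 | intermediate
6 | (Z)-5-(benzyloxy)-3-methylpent-2-en-1-ol | OC/C=C(/C)CCOCc1ccccc1 | intermediate
7 | [(2R,3S)-3-[2-(benzyloxy)ethyl]-3-methyloxiran-2-yl]methanol | OC[C@H]1O[C@@]1(C)CCOCc2ccccc2 | intermediate
8 | allylmagnesium chloride | C=CC[Mg]Cl | starting material
9 | (2S,3R)-3-[2-(benzyloxy)ethyl]-3-methylhex-5-ene-1,2-diol | OC[C@@H](O)[C@](C)(CC=C)CCOCc1ccccc1 | intermediate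
10 | C9,C10-bis-TBS ether of 9 | CC(C)(C)[Si](C)(C)OC[C@@H](O[Si](C)(C)C(C)(C)C)[C@](C)(CC=C)CCOCc1ccccc1 | intermediate
11 | (3R,4S)-4,5-bis(TBSO)-3-methyl-3-(prop-2-en-1-yl)pentan-1-ol | CC(C)(C)[Si](C)(C)OC[C@@H](O[Si](C)(C)C(C)(C)C)[C@](C)(CC=C)CCO | intermediate
12 | (4R,5S)-5,6-bis(TBSO)-4-(2-chloroethyl)-4-methylhex-1-ene | CC(C)(C)[Si](C)(C)OC[C@@H](O[Si](C)(C)C(C)(C)C)[C@](C)(CC=C)CCCl | intermediate
13 | methyl (3R,4S)-4,5-bis(TBSO)-3-(2-chloroethyl)-3-methylpentanoate | CC(C)(C)[Si](C)(C)OC[C@@H](O[Si](C)(C)C(C)(C)C)[C@](C)(CC(=O)OC)CCCl | intermediate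
14 | isobutyraldehyde | CC(C)C=O | starting material
15 | lithium enolate of 13 (not isolated) | COC(O[Li])=C[C@](C)(CCCl)[C@H](O[Si](C)(C)C(C)(C)C)CO[Si](C)(C)C(C)(C)C | intermediate
16 | aldol adduct, C4 carbinol, mixture at C4 and C5 | COC(=O)C(C(O)C(C)C)[C@](C)(CCCl)[C@H](O[Si](C)(C)C(C)(C)C)CO[Si](C)(C)C(C)(C)C | intermediate
17 | chloro β-keto ester, C5 epimers | COC(=O)C(C(=O)C(C)C)[C@](C)(CCCl)[C@H](O[Si](C)(C)C(C)(C)C)CO[Si](C)(C)C(C)(C)C | intermediate
18 | iodo β-keto ester, C5 epimers (key-step precursor) | COC(=O)C(C(=O)C(C)C)[C@](C)(CCI)[C@H](O[Si](C)(C)C(C)(C)C)CO[Si](C)(C)C(C)(C)C | intermediate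
19 | C3 alkylsamarium diiodide (not isolated) | COC(=O)C(C(=O)C(C)C)[C@](C)(CC[Sm](I)I)[C@H](O[Si](C)(C)C(C)(C)C)CO[Si](C)(C)C(C)(C)C | intermediate
20 | methyl (1R,2R,5S)-5-[(1S)-1,2-bis(TBSO)ethyl]-2-hydroxy-5-methyl-2-(propan-2-yl)cyclopentane-1-carboxylate (key-step product) | CC(C)(C)[Si](C)(C)OC[C@@H](O[Si](C)(C)C(C)(C)C)[C@@]1(C)CC[C@@](O)(C(C)C)[C@@H]1C(=O)OC | intermediate
21 | C4,C6-diol (C6 = CH2OH) | CC(C)(C)[Si](C)(C)OC[C@@H](O[Si](C)(C)C(C)(C)C)[C@@]1(C)CC[C@@](O)(C(C)C)[C@@H]1CO | intermediate
22 | β-hydroxy aldehyde (C6 = CHO) | CC(C)(C)[Si](C)(C)OC[C@@H](O[Si](C)(C)C(C)(C)C)[C@@]1(C)CC[C@@](O)(C(C)C)[C@@H]1C=O | intermediate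
23 | tributyl(2-methylallyl)stannane | CCCC[Sn](CCCC)(CCCC)CC(C)=C | starting material
24 | (6S) homoallylic alcohol | CC(C)(C)[Si](C)(C)OC[C@@H](O[Si](C)(C)C(C)(C)C)[C@@]1(C)CC[C@@](O)(C(C)C)[C@@H]1[C@@H](O)CC(C)=C | intermediate
25 | 4-methoxybenzoyl chloride | COc1ccc(cc1)C(=O)Cl | starting material
26 | C6 4-methoxybenzoate, bis-TBS | CC(C)(C)[Si](C)(C)OC[C@@H](O[Si](C)(C)C(C)(C)C)[C@@]1(C)CC[C@@](O)(C(C)C)[C@@H]1[C@@H](OC(=O)c2ccc(OC)cc2)CC(C)=C | intermediate
27 | C9 primary alcohol, C10–OTBS | OC[C@@H](O[Si](C)(C)C(C)(C)C)[C@@]1(C)CC[C@@](O)(C(C)C)[C@@H]1[C@@H](OC(=O)c2ccc(OC)cc2)CC(C)=C | intermediate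
28 | C9 aldehyde, C10–OTBS | O=C[C@@H](O[Si](C)(C)C(C)(C)C)[C@@]1(C)CC[C@@](O)(C(C)C)[C@@H]1[C@@H](OC(=O)c2ccc(OC)cc2)CC(C)=C | intermediate
29 | metathesis diene (C9 vinyl, C8 methallyl) | C=C[C@@H](O[Si](C)(C)C(C)(C)C)[C@@]1(C)CC[C@@](O)(C(C)C)[C@@H]1[C@@H](OC(=O)c2ccc(OC)cc2)CC(C)=C | intermediate
30 | C10-TBS ether of the target | COc1ccc(C(=O)O[C@H]2CC(C)=C[C@@H](O[Si](C)(C)C(C)(C)C)[C@@]3(C)CC[C@@](O)(C(C)C)[C@H]23)cc1 | intermediate
31 | CNP0211568.1 | COc1ccc(C(=O)O[C@H]2CC(C)=C[C@@H](O)[C@@]3(C)CC[C@@](O)(C(C)C)[C@H]23)cc1 | target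

Total step count: 22. Longest linear sequence: 22 steps, from 1.

Steps most likely to fail

Step 13. Two things may go wrong. The acidic C5–H may protonate the C3 organosamarium, which only removes the iodine. The C5 epimers may also exchange too slowly, so that part of the material closes with C6 cis to the C10 side chain.
The fallback moves to the β-keto amide series, which belongs to the same known reaction class but has a less acidic C5–H and a stronger donor for trivalent samarium. It sets out from 13.
- AlMe3/Me2NH·HCl converts the ester into the N,N-dimethylamide F1.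
- LiN(iPr)2 and isobutyraldehyde give the aldol adduct F2.
- Dess–Martin oxidation gives the chloro β-keto amide F3.
- NaI in acetone gives the iodo β-keto amide F4. Its C5 epimers are stable enough to be separated, and the unwanted one is re-equilibrated with DBU and recycled.
- SmI2 in THF closes the cyclopentanol amide F5.
- LiH2NBH3 reduces the amide to the primary alcohol, and the route is rejoined at 21.

Step 5. The allyl group may attack C10 instead of C1. The epoxide may also migrate within the magnesium alkoxide, open to a chlorohydrin, or undergo a hydride shift at the tertiary centre. The fallback masks the hydroxyl before the C–C bond is made and sets out from 7.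
- TBSCl/imidazole gives the epoxy silyl ether F6. With no alkoxide present, epoxide migration is shut off.
- Allylmagnesium chloride in Et2O opens the magnesium-activated epoxide from the rear at C1 to give the mono-silylated secondary alcohol F7.
- TBSOTf/2,6-lutidine silylates C10–OH, and the route is rejoined at 10.

Step 21. Ruthenium may load too slowly on the C9 vinyl group, which is flanked by the silyl ether and quaternary C1. Catalyst decay or intermolecular coupling at the methallyl end would then win. The fallback is a relay ring-closing metathesis and sets out from 28.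
- Wittig reaction with hex-5-en-1-yltriphenylphosphonium bromide and NaN(SiMe3)2 gives the relay triene F8.
- The second-generation Grubbs catalyst first engages the unhindered terminal alkene of F8 and expels cyclopentene, which places the ruthenium carbene on C9.
- The carbene closes onto C8, and the route is rejoined at 30.

Further compounds
F1 | step 13 | (3R,4S)-4,5-bis(TBSO)-3-(2-chloroethyl)-N,N,3-trimethylpentanamide | CC(C)(C)[Si](C)(C)OC[C@@H](O[Si](C)(C)C(C)(C)C)[C@](C)(CC(=O)N(C)C)CCCl
F2 | step 13 | aldol adduct of F1 with isobutyraldehyde, mixture at C4 and C5 | CN(C)C(=O)C(C(O)C(C)C)[C@](C)(CCCl)[C@H](O[Si](C)(C)C(C)(C)C)CO[Si](C)(C)C(C)(C)C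
F3 | step 13 | chloro β-keto N,N-dimethylamide, C5 epimers | CN(C)C(=O)C(C(=O)C(C)C)[C@](C)(CCCl)[C@H](O[Si](C)(C)C(C)(C)C)CO[Si](C)(C)C(C)(C)C
F4 | step 13 | iodo β-keto N,N-dimethylamide, C5 epimers | CN(C)C(=O)C(C(=O)C(C)C)[C@](C)(CCI)[C@H](O[Si](C)(C)C(C)(C)C)CO[Si](C)(C)C(C)(C)C
F5 | step 13 | cyclopentanol N,N-dimethylcarboxamide with C4–OH cis to C6 | CC(C)(C)[Si](C)(C)OC[C@@H](O[Si](C)(C)C(C)(C)C)[C@@]1(C)CC[C@@](O)(C(C)C)[C@@H]1C(=O)N(C)C
F6 | step 5 | C9-TBS ether of epoxy alcohol 7 | CC(C)(C)[Si](C)(C)OC[C@H]1O[C@@]1(C)CCOCc2ccccc2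
F7 | step 5 | C9-TBS ether of diol 9 (C10–OH free) | CC(C)(C)[Si](C)(C)OC[C@@H](O)[C@](C)(CC=C)CCOCc1ccccc1
F8 | step 21 | relay triene, C9 (Z)-hepta-1,6-dienyl analogue of 29 | C=CCCC/C=C\[C@@H](O[Si](C)(C)C(C)(C)C)[C@@]1(C)CC[C@@](O)(C(C)C)[C@@H]1[C@@H](OC(=O)c2ccc(OC)cc2)CC(C)=C
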